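The constants of this flask have to come out of the readings, and the one I chase here is how much target lasts.

in all of them: free catalyst 0.0640 M
- Wednesday's: substrate 0.800 M; coupling partner 1.60 M
- Saturday's: substrate 0.480 M; coupling partner 1.28 M
- Sunday's: substrate 2.40 M; coupling partner 1.60 M
- Tuesday's: substrate 0.800 M; coupling partner 1.60 M; target 0.640 M; time 5.8 min

| run | time / min | [target] / M |
|---|---|---|
| Wednesday's run | 0.72 | 0.081 |
| Wednesday's run | 1.4 | 0.137 |
| Wednesday's run | 2.2 | 0.195 |
| Wednesday's run | 2.9 | 0.236 |
| Wednesday's run | 3.6 | 0.267 |
| Wednesday's run | 4.3 | 0.283 |
| Wednesday's run | 5.1 | 0.296 |
| Wednesday's run | 5.8 | 0.315 |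
| Saturday's run | 0.72 | 0.040 |
| Saturday's run | 1.4 | 0.093 |
| Saturday's run | 2.2 | 0.129 |
| Saturday's run | 2.9 | 0.136 |
| Saturday's run | 3.6 | 0.163 |
| Saturday's run | 4.3 | 0.187 |
| Saturday's run | 5.1 | 0.187 |
| Saturday's run | 5.8 | 0.206 |
| Sunday's run | 0.72 | 0.193 |
| Sunday's run | 1.4 | 0.338 |
| Sunday's run | 2.2 | 0.452 |
| Sunday's run | 2.9 | 0.509 |
| Sunday's run | 3.6 | 0.563 |
| Sunday's run | 4.3 | 0.594 |
| Sunday's run | 5.1 | 0.633 |
| Sunday's run | 5.8 | 0.630 |

(each reading ± 0.006 M)

- Overall: substrate + coupling partner -> target, with free catalyst as catalyst.
- Constant volume, constant temperature.
- An order is taken over about fifteen percent of the charge, up and down.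
- A share of target counts the target that was charged too.

- apparent order in [substrate] of the starting rate, round the charge of the Wednesday's run (the rate where two percent of its substrate have turned into target) (one fixed amount of target, the same in the runs compared)
- apparent order in [coupling partner] of the starting rate, round the charge of the Wednesday's run (the rate where two percent of its substrate have turned into target)
- target in the Tuesday's run at 5.8 min, as a share of the substrate charged

The orders first. At the second reading, Sunday's run leads Wednesday's by a ratio that gives an order in substrate of about 0.822. Saturday's run differs from Wednesday's in both substrate and coupling partner, and at that reading it shows a larger share of its substrate as target. So I put the order in coupling partner near zero, as a loose reading.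

Tuesday's run is Wednesday's charge plus target. My first estimate simply adds the two:

(charged target + Wednesday's last reading) / substrate = 119 %

But that keeps the charged target whole, and nothing has shown that it stays whole. So measure the loss as a correction. Let κ be Wednesday's starting rate per substrate, taken from its first two readings:

κ = 0.159 min⁻¹

A first-order run with this κ and no loss turns this share of its substrate by 5.8 min:

L = 0.602

Now take the share of that yield each run really shows: Saturday's 0.713, Wednesday's 0.654, Sunday's 0.436. It falls from run to run as substrate rises, so I read one loss as growing with substrate. The straight line through Saturday's and Wednesday's shares meets zero substrate at: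

Q = 0.801

Objection: that remainder could be a dying catalyst, which would spare the charged target. But a fit in which the catalyst dies by itself stays 3.9 times the scatter from the readings, so I bet on target being lost, and it is a bet. If target is taken as made evenly, it has stood for about half the time, so Q is roughly the square root of the survival over the whole time:

s = Q² = 0.641

This s is the survival, the share of target present at the start that is still target after 5.8 min. Then:

Tuesday's share = (charged target × s + Wednesday's last reading) / substrate = 90.7 %

The forecast gave 0.9, 0.4 and 118 %, holding that “This points to catalyst dying with time”.

The flask gives 0.93, 0.10 and 90.3 %.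

    free catalyst + substrate → loaded catalyst + by-product (2.778 M⁻¹ min⁻¹)
    loaded catalyst + coupling partner → target + free catalyst (18.36 M⁻¹ min⁻¹)
    2 substrate → homo dimer (0.09180 M⁻¹ min⁻¹)
    target → decomposed product (0.07500 min⁻¹)

In Tuesday's run the charged target does not stay whole: it passes into decomposed product, and that step costs 40 percentage points. With the survival s, the reckoning stood at 90.7 % beside the flask's 90.3 %. Now put s to one for Tuesday's run. The charge stays whole, and the target made, taken from Wednesday's last reading, grows by the factor one over the square root of s, which gives 129 %. Tuesday's run without the decomposition gives 130 %.

(The numbers in the tables stem from a simulated flask with constants of no real substance; noise was put on by code.)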